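The reckoning here follows the charge of Q rather than the temperature.

| flask | Q | temperature | remark | time |
|---|---|---|---|---|
| south-west | 0.67 M | 85 °C | run made earlier |  |
| west | 1.5 M | 118 °C | run made earlier |  |
| gamma | 1.0 M |  | at 70 °C until 4.0 d, from then on at 130 °C | 12 d |
| epsilon | 1.0 M |  | at 70 °C throughout | 25 d |

south-west run (percent of the Q charged)

| time / d | Z / % | Q / % |
|---|---|---|
| 0.333 | 76.9 | 0.3 |
| 0.625 | 76.4 | 0 |
| 1.25 | 76.7 | 0 |
| 4.00 | 76.7 | 0 |

west run (percent of the Q charged)

| time / h | Z / % | Q / % |
|---|---|---|
| 4.00 | 60.5 | 0.1 |
| 8.00 | 60.0 | 0 |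
| 12.0 | 59.7 | 0.1 |
| 20.0 | 59.8 | 0 |

(readings scatter by 0.3 percentage points)

- the analysis behind the earlier runs scatters by 0.3 percentage points, standard deviation
- a reading or a percentage of Z counts all its forms, free or not

- the flask that ends with the higher amount of Z, in percent of the Q charged, or "neither" when 2 percentage points or less lies between them (gamma / epsilon / neither)
- final Z, as a percentage of the Q charged, in gamma
- final Z, as a percentage of the Q charged, in epsilon

A bench rule says that a loss grows in proportion to the charge. The west charge is 2.24 times the south-west charge, but its missing Z is 1.73 times as much, so these two runs, which differ in temperature as well, do not follow the rule. The ratio of lost to kept, however, grows 2.21 times.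

Suppose Q goes to Z at first order and to a loss at second order. The momentary share going to Z is then 1/(1 + K c_Q), where K is a selectivity factor. Integrating over c_Q from the charge c down to zero gives the final fraction Y = ln(1 + Kc)/(Kc), and for moderate Kc, lost over kept is close to Kc/2.

So I carry the loss ratio per molar of charge, ρ, the ratio of lost to kept divided by the charge. It reads 0.453 L mol⁻¹ in south-west and 0.448 L mol⁻¹ in west, mean 0.451 L mol⁻¹. Taking ρ as independent of temperature is an assumption, since both settings changed between these runs.

The south-west reading of Q at 0.333 d is 0.3%, no farther from zero than the scatter of 0.3 percentage points, and gamma waits 12.0 times that long before heating. If cooling to 70 °C slows Q by less than this factor, gamma and epsilon end alike, and my reckoning gives 68.9% for both.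

The forecast says neither, with 77% and 77%: “I take about 77% for both flasks”.

The flasks give neither, with 69.7% in gamma and 69.7% in epsilon, L counted in Z. That stands 7.3 points below the forecast, and gamma's own ratio per molar is 0.434 L mol⁻¹.

    2 Q → D (k = 0.240 L mol⁻¹ h⁻¹, Ea = 97.0 kJ mol⁻¹)
    Q → Z (k = 0.490 h⁻¹, Ea = 95.0 kJ mol⁻¹)
    L ⇌ Z, rate k3*(cs3 - [Z]) while solid is left; crystals form when [Z] > cs3 (solubility = 47.0 mM, k = 6.10 h⁻¹)
    (constants at 70 °C)

In gamma, Q passing into Z starts at 1.0 times the rate of Q passing into D, and stands at 2.5 times by 0.0457 d. Half of those turnovers are done by 1.10 h and 0.470 h, against the change of temperature at 4.0 d, and the second temperature changes nothing.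

For gamma's neighbour charged with 0.25 M, ρ gives 89.9%. The computed flask ends at 89.4%.

(The runs were generated by integration with constants of no real substance.)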